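**Retrosynthetic overview**
1. Ester C–O bond: target ⇒ tertiary azaphilone alcohol + octadecanoic acid; the C18 acid is assembled C7 + C6 + C5 by two copper-catalysed Grignard couplings.
2. Six-membered carbocycle (last ring): the 2-hydroxy-2-methyl-1,3-dione ⇒ ring-expanding α-ketol 1,2-acyl shift of a 7-acetyl-7-hydroxy-cyclopenta[c]pyran-6-one; the shift relays the carbinol configuration into C7.
3. That ketol ⇒ C-acetylation, then reagent-controlled enolate hydroxylation, of the bicyclic dienone 3-methyl-3,4-dihydrocyclopenta[c]pyran-6(7H)-one.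
4. Dihydropyran ring (second ring): Stork–Danheiser union of α'-dimethoxymethylated 3-methoxycyclopent-2-enone with the C3 unit of (R)-1-chloropropan-2-ol (source of C3), closed by acetal exchange.
5. Ring order: cyclopentenone (purchased) → dihydropyran → cyclohexenedione by 5→6 expansion; acylation last.

Assumption: (R)-1-chloropropan-2-ol and both antipodes of the oxaziridine of step 4 are bought enantiopure; the reagent used is the one that gives the 7R carbinol (sense to be established on the first run; the 7-epimer is a diastereomer and is removed on silica).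

The target is (3R,7R). Locants follow cyclopenta[c]pyran numbering for 10–15 and isochromene numbering for 16 and 26.

**Step 1**
Reactants: 1 3-methoxycyclopent-2-en-1-one; 2 trimethyl orthoformate
Product: 5 5-(dimethoxymethyl)-3-methoxycyclopent-2-en-1-one (racemic), via lithium enolate 3 (not isolated), via silyl dienol ether 4 (not isolated)
Conditions: LDA, THF, −78 °C; TMSCl, −78 to 0 °C (used cold, crude); then 2, TMSOTf (5 mol%), CH2Cl2, −78 °C
Reagents that add atoms: none
Why: Kinetic α'-deprotonation of the vinylogous ester is regiospecific, and the derived silyl dienol ether is attacked at C5 by the dimethoxycarbenium ion from the orthoformate (Mukaiyama-type α-dialkoxymethylation of a silyl enol ether), which installs the future C1 at the aldehyde oxidation level as an acetal that tolerates the organolithium of step 2; the C5 stereocentre is racemic and is erased in step 2.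

**Step 2**
Reactants: 5 5-(dimethoxymethyl)-3-methoxycyclopent-2-en-1-one; 6 (R)-1-chloropropan-2-ol
Product: 10 (3R)-3-methyl-3,4-dihydrocyclopenta[c]pyran-6(7H)-one, via dilithio reagent 7 (not isolated), via dialkoxide adduct 8 (not isolated), via hydroxy acetal enone 9 (not isolated)
Conditions: 6, n-BuLi (1.0 equiv) then lithium naphthalenide (2.0 equiv), THF, −78 °C; add 5, −78 °C; 1 M HCl, 0 °C to rt; then PPTS (cat.), PhMe, 80 °C (−MeOH)
Reagents that add atoms: water, O
Why: Stork–Danheiser sequence in which the β-oxido alkyllithium (reductive lithiation of the chlorohydrin alkoxide, stable to β-elimination at −78 °C) adds 1,2 to the vinylogous ester carbonyl, aqueous acid transposes the carbonyl to the enone, and the side-chain hydroxyl then exchanges into the acetal and loses methanol to give the conjugated cyclic enol ether; C3 is carried unchanged from 6 (no bond to it is touched) and the C4 stereocentre of 9 becomes sp2.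

**Step 3**
Reactants: 10 (3R)-3-methyl-3,4-dihydrocyclopenta[c]pyran-6(7H)-one; 11 1-acetylimidazole
Product: 13 (3R)-7-acetyl-3-methyl-3,4-dihydrocyclopenta[c]pyran-6(7H)-one, via lithium enolate 12 (not isolated)
Conditions: LiHMDS (2.2 equiv), THF, −78 °C; 11, −78 to 0 °C; 1 M HCl work-up
Reagents that add atoms: none
Why: C7 is the only enolisable position α to the ketone, and its lithium enolate is C-acylated by the acylimidazole (crossed Claisen condensation), the second equivalent of base holding the product as its stabilised β-diketone enolate; C7 remains an enolised, stereochemically undefined centre.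

**Step 4**
Reactants: 13 (3R)-7-acetyl-3-methyl-3,4-dihydrocyclopenta[c]pyran-6(7H)-one
Product: 15 (3R,7R)-7-acetyl-7-hydroxy-3-methyl-3,4-dihydrocyclopenta[c]pyran-6(7H)-one, via sodium enolate 14 (not isolated)
Conditions: NaHMDS (1.1 equiv), THF, −78 °C; [(8,8-dichlorocamphoryl)sulfonyl]oxaziridine (1.3 equiv) of the handedness required for 15, −78 °C; AcOH quench at −78 °C; chromatography
Reagents that add atoms: [(8,8-dichlorocamphoryl)sulfonyl]oxaziridine, CC1(C)C2CCC13CS(=O)(=O)N4OC34C2(Cl)Cl
Why: Davis enolate hydroxylation in which the β-diketone enolate is oxidised at its central carbon by the enantiopure N-sulfonyloxaziridine, which differentiates the enolate faces (reagent control, C3 being too remote to interfere) to set the 7R carbinol; because C3 is fixed the minor 7-epimer is a diastereomer removed on silica, and the cold acidic quench prevents base-induced ketol shifts.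

**Step 5**
Reactants: 15 (3R,7R)-7-acetyl-7-hydroxy-3-methyl-3,4-dihydrocyclopenta[c]pyran-6(7H)-one
Product: 16 (3R,7R)-7-hydroxy-3,7-dimethyl-3,4-dihydro-6H-isochromene-6,8(7H)-dione
Conditions: Cu(OTf)2 (10 mol%), 2,2'-bipyridine (11 mol%), 4 Å MS, CH2Cl2, 25 °C
Reagents that add atoms: none
Why: Proposed new method: a chelation-controlled, stereospecific ring-expanding α-ketol (acyloin) rearrangement of a 2-acetyl-2-hydroxycyclopentenone to a 2-hydroxy-2-methylcyclohexene-1,3-dione, not yet shown on this substrate class; Cu(II) binds the tertiary OH and the acetyl C=O in a five-membered s-cis chelate, which polarises the acetyl carbonyl so that the ring acyl carbon C6 migrates suprafacially from the carbinol carbon C7 to the acetyl carbon (5→6 expansion; old C7 becomes C8=O, the acetyl carbon becomes C7), the hydroxyl therefore stays on the same ring face and the 7R carbinol is relayed into the 7R quaternary centre (1,2-chirality transfer; an acetyl shuttle to C6 followed by expansion converges on the same epimer), the driving force being release of cyclopentenone strain and the new vinylogous-ester conjugation of C8=O with the enol ether; the closest known reaction types are the Lewis-acid α-ketol ring expansion of 1-acylcycloalkanols (steroid D-homoannulation) and Cu(II)/bis(oxazoline)-catalysed α-ketol rearrangements of β-hydroxy-α-dicarbonyl compounds.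

**Step 6**
Reactants: 17 1-bromoheptane; 18 1-bromo-6-chlorohexane
Product: 20 1-chlorotridecane, via heptylmagnesium bromide 19 (not isolated)
Conditions: 17, Mg, THF, 25–40 °C; then 18, Li2CuCl4 (2 mol%), THF, −10 to 0 °C
Reagents that add atoms: none
Why: Tamura–Kochi copper-catalysed sp3–sp3 coupling of an alkyl Grignard reagent, which reacts at the C–Br bond and leaves the C–Cl bond untouched, giving the C13 chloride without oligomerisation.

**Step 7**
Reactants: 20 1-chlorotridecane; 21 5-bromopentanoic acid
Product: 24 octadecanoic acid, via tridecylmagnesium chloride 22 (not isolated), via chloromagnesium 5-bromopentanoate 23 (not isolated)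
Conditions: 20, Mg, THF, reflux (I2 initiation); 21, MeMgCl (1.0 equiv), THF, −20 °C; combine, Li2CuCl4 (3 mol%), −20 to 0 °C; 1 M HCl
Reagents that add atoms: none
Why: The same copper-catalysed Grignard–alkyl bromide coupling, run on the preformed magnesium carboxylate so that the acid proton is masked and the Grignard reagent attacks only the primary C–Br bond, completing the C18 chain (13 + 5).

**Step 8**
Reactants: 24 octadecanoic acid; 16 (3R,7R)-7-hydroxy-3,7-dimethyl-3,4-dihydro-6H-isochromene-6,8(7H)-dione
Product: 26 (3R,7R)-3,7-dimethyl-6,8-dioxo-3,4,7,8-tetrahydro-6H-isochromen-7-yl octadecanoate, via octadecanoyl chloride 25 (not isolated)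
Conditions: 24, (COCl)2, DMF (cat.), CH2Cl2, 0 °C to rt, evaporate; then 16, Et3N, DMAP (0.2 equiv), CH2Cl2, 0 °C to rt
Reagents that add atoms: none
Why: Acid chloride formation (DMF/oxalyl chloride activation) followed by DMAP-catalysed acylation of the hindered tertiary alcohol, a reaction type used for 7-O-acylation of azaphilones; the C7–O bond is retained so no stereocentre is touched, and only tertiary amines are present so the amine-sensitive pyran ring is not attacked.

**Compound list**
1 | 3-methoxycyclopent-2-en-1-one | COC1=CC(=O)CC1 | starting material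
2 | trimethyl orthoformate | COC(OC)OC | starting material
3 | lithium 4-methoxycyclopenta-1,4-dien-1-olate (α'-enolate of 1) | COC1=CC(O[Li])=CC1 | intermediate
4 | 1-methoxy-3-[(trimethylsilyl)oxy]cyclopenta-1,3-diene | COC1=CC(O[Si](C)(C)C)=CC1 | intermediate
5 | 5-(dimethoxymethyl)-3-methoxycyclopent-2-en-1-one (racemic) | COC1=CC(=O)C(C(OC)OC)C1 | intermediate
6 | (R)-1-chloropropan-2-ol | C[C@@H](O)CCl | starting material
7 | lithium (2R)-1-lithiopropan-2-olate | [Li]C[C@@H](C)O[Li] | intermediate
8 | dilithium 5-(dimethoxymethyl)-3-methoxy-1-[(2R)-2-oxidopropyl]cyclopent-2-en-1-olate (1,2-adduct, diastereomer mixture) | COC1=CC(O[Li])(C[C@@H](C)O[Li])C(C(OC)OC)C1 | intermediate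
9 | 4-(dimethoxymethyl)-3-[(2R)-2-hydroxypropyl]cyclopent-2-en-1-one (C4 epimers) | O=C1C=C(C[C@@H](C)O)C(C(OC)OC)C1 | intermediate
10 | (3R)-3-methyl-3,4-dihydrocyclopenta[c]pyran-6(7H)-one | O=C1C=C2C[C@@H](C)OC=C2C1 | intermediate
11 | 1-acetylimidazole | CC(=O)n1ccnc1 | starting material
12 | lithium enolate of 10 (lithium (3R)-3-methyl-3,4-dihydrocyclopenta[c]pyran-6-olate) | [Li]OC1C=C2C[C@@H](C)OC=C2C=1 | intermediate
13 | (3R)-7-acetyl-3-methyl-3,4-dihydrocyclopenta[c]pyran-6(7H)-one (keto form shown; enolised) | CC(=O)C1C(=O)C=C2C[C@@H](C)OC=C21 | intermediate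
14 | sodium enolate of 13 | CC(=O)C1=C(O[Na])C=C2C[C@@H](C)OC=C21 | intermediate
15 | (3R,7R)-7-acetyl-7-hydroxy-3-methyl-3,4-dihydrocyclopenta[c]pyran-6(7H)-one | CC(=O)[C@@]1(O)C(=O)C=C2C[C@@H](C)OC=C21 | intermediate
16 | (3R,7R)-7-hydroxy-3,7-dimethyl-3,4-dihydro-6H-isochromene-6,8(7H)-dione | O[C@]1(C)C(=O)C=C2C[C@@H](C)OC=C2C1=O | intermediate
17 | 1-bromoheptane | CCCCCCCBr | starting material
18 | 1-bromo-6-chlorohexane | ClCCCCCCBr | starting material
19 | heptylmagnesium bromide | CCCCCCC[Mg]Br | intermediate
20 | 1-chlorotridecane | CCCCCCCCCCCCCCl | intermediate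
21 | 5-bromopentanoic acid | OC(=O)CCCCBr | starting material
22 | tridecylmagnesium chloride | CCCCCCCCCCCCC[Mg]Cl | intermediate
23 | chloromagnesium 5-bromopentanoate | BrCCCCC(=O)O[Mg]Cl | intermediate
24 | octadecanoic acid | CCCCCCCCCCCCCCCCCC(=O)O | intermediate
25 | octadecanoyl chloride | CCCCCCCCCCCCCCCCCC(=O)Cl | intermediate
26 | (3R,7R)-3,7-dimethyl-6,8-dioxo-3,4,7,8-tetrahydro-6H-isochromen-7-yl octadecanoate | CCCCCCCCCCCCCCCCCC(=O)O[C@]1(C)C(=O)C=C2C[C@@H](C)OC=C2C1=O | target

**Step count**
Total steps: 8. Longest linear sequence: 6 (steps 1, 2, 3, 4, 5, 8); the acid branch is 3 steps (6, 7, 8).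

**Three steps most likely to fail**

Step 5 (the proposed new ring expansion). The risks are leakage through a non-chelated s-trans transition state (erosion at C7), vinyl instead of acyl migration, or an unfavourable equilibrium. The fallback uses known chemistry, sets out from 10 and comes back at 16. The lithium enolate of 10 is added to acetaldehyde (LiHMDS, THF, −78 °C) to give (3R)-7-(1-hydroxyethyl)-3-methyl-3,4-dihydrocyclopenta[c]pyran-6(7H)-one F1. Acid-catalysed dehydration (TsOH cat., benzene, 60 °C) gives (3R)-7-ethylidene-3-methyl-3,4-dihydrocyclopenta[c]pyran-6(7H)-one F2. Nucleophilic epoxidation of the exocyclic enone (t-BuOOH, DBU) gives the spiro-epoxy ketone (3R)-3,3'-dimethyl-3,4-dihydro-6H-spiro[cyclopenta[c]pyran-7,2'-oxiran]-6-one F3. BF3·OEt2 then effects the classical 1,2-acyl shift of an α,β-epoxy ketone to the ring-expanded 1,3-dione, obtained as its enol (3R)-8-hydroxy-3,7-dimethyl-3,4-dihydro-6H-isochromen-6-one F4. Oxidation at C7 with IBX, the standard oxidative hydroxylation that closes azaphilone syntheses, gives 16 and its 7-epimer (3R,7S)-7-hydroxy-3,7-dimethyl-3,4-dihydro-6H-isochromene-6,8(7H)-dione F5; these are diastereomers and are separated by chromatography.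

Step 2 (β-oxido alkyllithium addition and cascade). The risks are enolisation of 5 or β-elimination of methoxide instead of 1,2-addition, and single-electron reduction of 5 by residual naphthalenide. The fallback sets out from 5 and comes back at 9. Allylmagnesium bromide adds to 5 (THF, −78 °C) and mild hydrolysis (aqueous oxalic acid) gives 3-allyl-4-(dimethoxymethyl)cyclopent-2-en-1-one F6. Tsuji–Wacker oxidation (PdCl2, CuCl, O2, DMF/H2O) gives 4-(dimethoxymethyl)-3-(2-oxopropyl)cyclopent-2-en-1-one F7. An (R)-selective (anti-Prelog) ketoreductase with NADPH/i-PrOH reduces the methyl ketone to 9, which is closed to 10 with acid as in step 2; C3 is then set by the enzyme instead of coming from 6.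

Step 4 (reagent-controlled hydroxylation). The risk is low facial selectivity on this fulvenoid β-diketone enolate. The fallback sets out from 13 and comes back at 15. It gives up reagent control: the enol of 13 is oxidised with dimethyldioxirane (acetone, −40 °C) to a roughly 1:1 mixture of 15 and its 7-epimer (3R,7S)-7-acetyl-7-hydroxy-3-methyl-3,4-dihydrocyclopenta[c]pyran-6(7H)-one F8, and the two diastereomers (C3 is fixed) are resolved by chromatography or crystallisation.

**Further compounds**
F1 | step 5 | (3R)-7-(1-hydroxyethyl)-3-methyl-3,4-dihydrocyclopenta[c]pyran-6(7H)-one | CC(O)C1C(=O)C=C2C[C@@H](C)OC=C21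
F2 | step 5 | (3R)-7-ethylidene-3-methyl-3,4-dihydrocyclopenta[c]pyran-6(7H)-one | CC=C1C(=O)C=C2C[C@@H](C)OC=C21
F3 | step 5 | (3R)-3,3'-dimethyl-3,4-dihydro-6H-spiro[cyclopenta[c]pyran-7,2'-oxiran]-6-one | CC1OC12C(=O)C=C3C[C@@H](C)OC=C32
F4 | step 5 | (3R)-8-hydroxy-3,7-dimethyl-3,4-dihydro-6H-isochromen-6-one | O=C1C=C2C[C@@H](C)OC=C2C(O)=C1C
F5 | step 5 | (3R,7S)-7-hydroxy-3,7-dimethyl-3,4-dihydro-6H-isochromene-6,8(7H)-dione | O[C@@]1(C)C(=O)C=C2C[C@@H](C)OC=C2C1=O
F6 | step 2 | 3-allyl-4-(dimethoxymethyl)cyclopent-2-en-1-one | C=CCC1=CC(=O)CC1C(OC)OC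
F7 | step 2 | 4-(dimethoxymethyl)-3-(2-oxopropyl)cyclopent-2-en-1-one | CC(=O)CC1=CC(=O)CC1C(OC)OC
F8 | step 4 | (3R,7S)-7-acetyl-7-hydroxy-3-methyl-3,4-dihydrocyclopenta[c]pyran-6(7H)-one | CC(=O)[C@]1(O)C(=O)C=C2C[C@@H](C)OC=C21
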